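**Retrosynthetic overview**
1. Target 23 ⇐ double senecioylation of anti-diol 21 ⇐ hydroxyl-directed reduction of hydroxy-dione 20 ⇐ ligand-controlled conjugate borylation/oxidation of tricyclic dienedione 18.
2. Key disconnection: the cyclobutane bond C10–C11 of 18 (quaternary C10), formed by intramolecular oxidative coupling of the two α'-enolates of cis-fused bis-enone 16. Both α-carbons are natively nucleophilic; one is oxidised to an α-keto radical (enolonium equivalent) and captured by the other.
3. 16 ⇐ allylic oxidation and ring-closing metathesis of dienone 14 ⇐ Johnson–Claisen rearrangement of cis-cyclohexenol 8, which relays C–O to the cis C–C bond.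
4. 8 ⇐ CBS reduction of enone 7 ⇐ enamine-catalysed Michael/aldol annulation of 3,3-dimethylpent-4-enal (from prenol) with ethyl vinyl ketone.
5. Ring order: six-membered ring (step 2), seven-membered ring (step 6), four-membered ring (step 8).

Assumption: tricyclic compounds carry longipinane numbering (C1 ketone, C2=C3, O at C7 and C9, cyclobutane C4/C5/C11/C10); compounds 11 and 13–16 are carried as both epimers at the methyl-bearing carbon next to the carbonyl, which is planarised in step 8.

**Step 1**
Reactants: 1 3-methylbut-2-en-1-ol (prenol); 2 ethyl vinyl ether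
Product: 4 3,3-dimethylpent-4-enal, via prenyl vinyl ether 3 (not isolated)
Conditions: 2 (10 equiv), Pd(OAc)2 (0.5 mol%), 1,10-phenanthroline (0.5 mol%), 60 °C; excess 2 distilled off; then neat, 140 °C, sealed tube
Reagents that add atoms: none
Why: Palladium-catalysed vinyl ether exchange followed by Claisen rearrangement of the allyl vinyl ether through a chair transition state; no stereocentre is formed.

**Step 2**
Reactants: 4 3,3-dimethylpent-4-enal; 5 pent-1-en-3-one (ethyl vinyl ketone)
Product: 7 (4R)-2-methyl-4-(2-methylbut-3-en-2-yl)cyclohex-2-en-1-one, via keto aldehyde 6 (not isolated)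
Conditions: (S)-2-[methoxy(diphenyl)methyl]pyrrolidine (10 mol%), ethyl 3,4-dihydroxybenzoate (20 mol%), 5 (1.5 equiv), neat, 4 → 23 °C; then LiOH·H2O (0.3 equiv), i-PrOH, 23 °C
Reagents that add atoms: none
Why: Enamine-catalysed Michael addition, in which the E-enamine is attacked on the face away from the diphenyl(methoxy)methyl group and so gives (2S)-6, followed by intramolecular aldol condensation (Robinson-type annulation) that leaves the new stereocentre untouched.

**Step 3**
Reactants: 7 (4R)-2-methyl-4-(2-methylbut-3-en-2-yl)cyclohex-2-en-1-one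
Product: 8 (1S,4R)-2-methyl-4-(2-methylbut-3-en-2-yl)cyclohex-2-en-1-ol
Conditions: (R)-2-methyl-CBS-oxazaborolidine (20 mol%), catecholborane (1.5 equiv), toluene, −78 °C
Reagents that add atoms: none
Why: Corey–Bakshi–Shibata 1,2-reduction, where the (R)-oxazaborolidine (alkenyl side as the large group) delivers hydride to give the (1S)-alcohol cis to the C4 substituent under reagent control; catecholborane leaves the vinyl group alone at −78 °C.

**Step 4**
Reactants: 8 (1S,4R)-2-methyl-4-(2-methylbut-3-en-2-yl)cyclohex-2-en-1-ol; 9 triethyl orthopropionate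
Product: 11 ethyl 2-[(1S,6R)-2-methyl-6-(2-methylbut-3-en-2-yl)cyclohex-2-en-1-yl]propanoate, via ketene acetal 10 (not isolated)
Conditions: 9 (6 equiv), EtCO2H (0.1 equiv), xylene, 140 °C, EtOH distilled off
Reagents that add atoms: none
Why: Johnson–Claisen rearrangement, in which the ketene acetal on the pseudoaxial oxygen rearranges suprafacially so the new C–C bond forms on the face that carried oxygen, cis to the 2-methylbut-3-en-2-yl group, and the ring alkene moves to the position needed later.

**Step 5**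
Reactants: 11 ethyl 2-[(1S,6R)-2-methyl-6-(2-methylbut-3-en-2-yl)cyclohex-2-en-1-yl]propanoate; 12 vinylmagnesium bromide
Product: 14 4-[(1S,6R)-2-methyl-6-(2-methylbut-3-en-2-yl)cyclohex-2-en-1-yl]pent-1-en-3-one, via Weinreb amide 13 (not isolated)
Conditions: MeNHOMe·HCl (1.5 equiv), i-PrMgCl (3.0 equiv), THF, −20 °C; then 12 (2.5 equiv), 0 °C; inverse quench into cold 1 M HCl
Reagents that add atoms: N,O-dimethylhydroxylamine hydrochloride, CNOC.Cl (N-methoxy-N-methyl group of 13 only)
Why: One-pot Weinreb amide formation and Grignard addition, where the chelated tetrahedral intermediate prevents over-addition; ring stereocentres are not touched.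

**Step 6**
Reactants: 14 4-[(1S,6R)-2-methyl-6-(2-methylbut-3-en-2-yl)cyclohex-2-en-1-yl]pent-1-en-3-one
Product: 15 (4aR,9aS)-1,5,5,9-tetramethyl-3,4,4a,5,9,9a-hexahydro-8H-benzo[7]annulen-8-one
Conditions: second-generation Hoveyda–Grubbs catalyst (5 mol%), toluene (2 mM), 80 °C
Reagents that add atoms: none
Why: Ring-closing metathesis of the vinyl ketone with the neopentyl vinyl group closes the cis-fused cycloheptenone with loss of ethene; the trisubstituted ring alkene is inert.

**Step 7**
Reactants: 15 (4aR,9aS)-1,5,5,9-tetramethyl-3,4,4a,5,9,9a-hexahydro-8H-benzo[7]annulen-8-one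
Product: 16 (4aR,9aS)-1,5,5,9-tetramethyl-4a,5,9,9a-tetrahydro-3H-benzo[7]annulene-3,8(4H)-dione
Conditions: Rh2(caprolactamate)4 (1 mol%), t-BuOOH (5 equiv), K2CO3 (0.5 equiv), CH2Cl2, 23 °C
Reagents that add atoms: tert-butyl hydroperoxide, CC(C)(C)OO
Why: Radical allylic oxidation, with tert-butylperoxyl abstracting hydrogen from the ring CH2 next to the CH= carbon and the allylic peroxide collapsing to the 3-methylcyclohexenone; no stereocentre is touched.

**Step 8**
Reactants: 16 (4aR,9aS)-1,5,5,9-tetramethyl-4a,5,9,9a-tetrahydro-3H-benzo[7]annulene-3,8(4H)-dione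
Product: 18 (4R,5S,10R,11R)-longipina-2,7-diene-1,9-dione, via dilithium bis-dienolate 17 (not isolated)
Conditions: LiN(iPr)2 (2.3 equiv), THF, −78 °C, 1 h; then CuCl2 (2.3 equiv) in DMF, −78 → 0 °C
Reagents that add atoms: none
Why: Proposed new method: kinetic α'-deprotonation of both enones (C4 and C9 of 16; the seven-ring C=C blocks the other α-side) gives a bis(cross-conjugated dienolate) in which the axial seven-ring enolate carbon sits 1,3-diaxial over the six-ring enolate carbon, CuCl2 oxidises one enolate to an α-keto radical (enolonium equivalent) that is captured by the other enolate, and the resulting ketyl is oxidised at once, so the strained cyclobutane and quaternary C10 form irreversibly with the cis ring fusion allowing only the (10R,11R) mode; the closest known reaction type is copper- or iron-mediated oxidative coupling of ketone enolates to 1,4-diketones, including closure of 1,6-dicarbonyl bis-enolates to cyclobutane-1,2-dicarbonyl compounds.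

**Step 9**
Reactants: 18 (4R,5S,10R,11R)-longipina-2,7-diene-1,9-dione
Product: 20 (4R,5S,7R,10R,11R)-7-hydroxylongipin-2-ene-1,9-dione, via pinacol boronate 19 (not isolated)
Conditions: B2pin2 (1.2 equiv), CuCl (5 mol%), (R,R)-QuinoxP* (6 mol%), NaOtBu (10 mol%), MeOH (2 equiv), THF, 0 °C; then NaBO3·4H2O, THF/H2O, 23 °C
Reagents that add atoms: bis(pinacolato)diboron, CC1(C)OB(OC1(C)C)B1OC(C)(C)C(C)(C)O1 (boryl group of 19); sodium perborate tetrahydrate, [Na+].[O-]OB=O.O.O.O.O (oxygen of 20)
Why: Copper-catalysed conjugate borylation of the disubstituted seven-ring enone only (the β,β-disubstituted bicyclic enone is inert) and C–B oxidation with retention; the two faces of this enone are related by the local mirror plane of the bicyclo[4.1.1]octane unit, so the chiral ligand, its enantiomer fixed in a pilot run, sets C7 as R.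

**Step 10**
Reactants: 20 (4R,5S,7R,10R,11R)-7-hydroxylongipin-2-ene-1,9-dione
Product: 21 (4R,5S,7R,9R,10R,11R)-7,9-dihydroxylongipin-2-en-1-one
Conditions: Me4NBH(OAc)3 (5 equiv), MeCN/AcOH (1:1), −30 °C
Reagents that add atoms: none
Why: Evans–Saksena reduction, in which the C7 alkoxy(diacetoxy)borohydride delivers hydride intramolecularly to the C9 ketone from the face of the C7 oxygen, giving the anti (7R,9R) diol while the enone stays intact.

**Step 11**
Reactants: 21 (4R,5S,7R,9R,10R,11R)-7,9-dihydroxylongipin-2-en-1-one; 22 3-methylbut-2-enoyl chloride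
Product: 23 (4R,5S,7R,9R,10R,11R)-1-oxolongipin-2-ene-7,9-diyl bis(3-methylbut-2-enoate)
Conditions: 22 (5 equiv), DMAP (0.5 equiv), pyridine, CH2Cl2, 0 → 40 °C
Reagents that add atoms: none
Why: DMAP-catalysed acylation (acylpyridinium transfer) of both hindered secondary alcohols; no stereocentre is affected.

**Compound list**
1 | 3-methylbut-2-en-1-ol (prenol) | CC(C)=CCO | starting material
2 | ethyl vinyl ether | C=COCC | starting material
3 | 3-methylbut-2-enyl vinyl ether (prenyl vinyl ether) | CC(C)=CCOC=C | intermediate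
4 | 3,3-dimethylpent-4-enal | C=CC(C)(C)CC=O | intermediate
5 | pent-1-en-3-one (ethyl vinyl ketone) | C=CC(=O)CC | starting material
6 | (2S)-2-(2-methylbut-3-en-2-yl)-5-oxoheptanal | O=C[C@@H](CCC(=O)CC)C(C)(C)C=C | intermediate
7 | (4R)-2-methyl-4-(2-methylbut-3-en-2-yl)cyclohex-2-en-1-one | O=C1CC[C@@H](C(C)(C)C=C)C=C1C | intermediate
8 | (1S,4R)-2-methyl-4-(2-methylbut-3-en-2-yl)cyclohex-2-en-1-ol (OH cis to the C4 group) | CC1=C[C@H](C(C)(C)C=C)CC[C@@H]1O | intermediate
9 | triethyl orthopropionate (1,1,1-triethoxypropane) | CCC(OCC)(OCC)OCC | starting material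
10 | 1-ethoxyprop-1-enyl ether of 8 (mixed ketene acetal on O1) | CC=C(OCC)O[C@H]1CC[C@@H](C(C)(C)C=C)C=C1C | intermediate
11 | ethyl 2-[(1S,6R)-2-methyl-6-(2-methylbut-3-en-2-yl)cyclohex-2-en-1-yl]propanoate (both C2 epimers; ring substituents cis) | CCOC(=O)C(C)[C@H]1C(C)=CCC[C@H]1C(C)(C)C=C | intermediate
12 | vinylmagnesium bromide | C=C[Mg]Br | starting material
13 | N-methoxy-N-methyl-2-[(1S,6R)-2-methyl-6-(2-methylbut-3-en-2-yl)cyclohex-2-en-1-yl]propanamide | CON(C)C(=O)C(C)[C@H]1C(C)=CCC[C@H]1C(C)(C)C=C | intermediate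
14 | 4-[(1S,6R)-2-methyl-6-(2-methylbut-3-en-2-yl)cyclohex-2-en-1-yl]pent-1-en-3-one | C=CC(=O)C(C)[C@H]1C(C)=CCC[C@H]1C(C)(C)C=C | intermediate
15 | (4aR,9aS)-1,5,5,9-tetramethyl-3,4,4a,5,9,9a-hexahydro-8H-benzo[7]annulen-8-one (cis-fused cyclohexene/cycloheptenone; C9 epimers) | CC1C(=O)C=CC(C)(C)[C@@H]2CCC=C(C)[C@H]12 | intermediate
16 | (4aR,9aS)-1,5,5,9-tetramethyl-4a,5,9,9a-tetrahydro-3H-benzo[7]annulene-3,8(4H)-dione (cis-fused bis-enone; C9 epimers) | CC1C(=O)C=CC(C)(C)[C@@H]2CC(=O)C=C(C)[C@H]12 | intermediate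
17 | dilithium bis-dienolate of 16 (enolate carbons C4 and C9) | [Li+].[Li+].CC1=C([O-])C=CC(C)(C)[C@@H]2C=C([O-])C=C(C)[C@H]12 | intermediate
18 | (4R,5S,10R,11R)-longipina-2,7-diene-1,9-dione (2,6,6,9-tetramethyltricyclo[5.4.0.0^2,8]undeca-4,9-diene-3,11-dione) | C1=CC(=O)[C@@]2(C)[C@@H]3C(=O)C=C(C)[C@H]2[C@@H]3C1(C)C | intermediate
19 | (4R,5S,7R,10R,11R)-7-(4,4,5,5-tetramethyl-1,3,2-dioxaborolan-2-yl)longipin-2-ene-1,9-dione | CC4(C)OB(OC4(C)C)[C@@H]1CC(=O)[C@@]2(C)[C@@H]3C(=O)C=C(C)[C@H]2[C@@H]3C1(C)C | intermediate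
20 | (4R,5S,7R,10R,11R)-7-hydroxylongipin-2-ene-1,9-dione | O[C@@H]1CC(=O)[C@@]2(C)[C@@H]3C(=O)C=C(C)[C@H]2[C@@H]3C1(C)C | intermediate
21 | (4R,5S,7R,9R,10R,11R)-7,9-dihydroxylongipin-2-en-1-one (anti-diol) | O[C@@H]1C[C@@H](O)[C@@]2(C)[C@@H]3C(=O)C=C(C)[C@H]2[C@@H]3C1(C)C | intermediate
22 | 3-methylbut-2-enoyl chloride (senecioyl chloride) | CC(C)=CC(Cl)=O | starting material
23 | (4R,5S,7R,9R,10R,11R)-1-oxolongipin-2-ene-7,9-diyl bis(3-methylbut-2-enoate) | CC(C)=CC(=O)O[C@@H]1C[C@@H](OC(=O)C=C(C)C)[C@@]2(C)[C@@H]3C(=O)C=C(C)[C@H]2[C@@H]3C1(C)C | target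

**Step count**
Total steps: 11. Longest linear sequence: 11 (fully linear from prenol).

**Steps most likely to fail, with fallbacks**

Step 8 (oxidative closure of the cyclobutane). The tertiary seven-ring enolate may form slowly, or chlorination and intermolecular coupling may compete. The fallback sets out from 16 and comes back at 18. Compound 16 is converted with LiN(iPr)2 and Me3SiCl at −78 °C into the isolable bis(trimethylsilyl) dienol ether F5. F5 is then oxidised with (NH4)2Ce(NO3)6 (2.2 equiv) and NaHCO3 in MeCN at −30 °C. One neutral silyl enol ether is oxidised to its radical cation and attacked by the other inside the cis-fused frame, and loss of both silyl groups gives 18.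

Step 9 (C7 oxygenation). The β-carbon is neopentyl, and the stereocentre depends entirely on the ligand. The fallback sets out from 18 and comes back at 21. Wacker-type oxidation of the seven-ring enone (Na2PdCl4 cat., t-BuOOH, AcOH/H2O, 50 °C) gives the 7,9-diketone, longipin-2-ene-1,7,9-trione F6. Double asymmetric transfer hydrogenation of F6 with RuCl(TsDPEN)(p-cymene) (the TsDPEN enantiomer that gives the 7R,9R product) in HCO2H/Et3N reduces both saturated ketones under catalyst control to the anti-diol 21, bypassing steps 9 and 10.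

Step 4 (Johnson–Claisen next to the quaternary carbon). The allylic alcohol may ionise or eliminate under hot acidic conditions, and the new bond forms beside a tert-alkyl group. The fallback sets out from 8 and comes back at 13. Alcohol 8 is acylated with propionyl chloride/pyridine to the propanoate F1. LiN(iPr)2 and Me3SiCl in THF at −78 °C give the trimethylsilyl ketene acetal F2, which undergoes Ireland–Claisen rearrangement on warming to 23–60 °C with the same suprafacial transfer, giving the trimethylsilyl ester F3. Aqueous work-up gives the carboxylic acid F4. 1,1'-Carbonyldiimidazole followed by MeNHOMe·HCl converts F4 into Weinreb amide 13, which is treated with 12 as in step 5.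

**Further compounds**
F1 | step 4 | (1S,4R)-2-methyl-4-(2-methylbut-3-en-2-yl)cyclohex-2-en-1-yl propanoate | CCC(=O)O[C@H]1CC[C@@H](C(C)(C)C=C)C=C1C
F2 | step 4 | trimethylsilyl ketene acetal of F1 (1-(trimethylsilyloxy)prop-1-enyl ether of 8) | CC=C(O[Si](C)(C)C)O[C@H]1CC[C@@H](C(C)(C)C=C)C=C1C
F3 | step 4 | trimethylsilyl 2-[(1S,6R)-2-methyl-6-(2-methylbut-3-en-2-yl)cyclohex-2-en-1-yl]propanoate | C[Si](C)(C)OC(=O)C(C)[C@H]1C(C)=CCC[C@H]1C(C)(C)C=C
F4 | step 4 | 2-[(1S,6R)-2-methyl-6-(2-methylbut-3-en-2-yl)cyclohex-2-en-1-yl]propanoic acid | OC(=O)C(C)[C@H]1C(C)=CCC[C@H]1C(C)(C)C=C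
F5 | step 8 | bis(trimethylsilyl) dienol ether of 16 (silyloxy groups at C3 and C8; enol carbons C4 and C9) | CC1=C(O[Si](C)(C)C)C=CC(C)(C)[C@@H]2C=C(O[Si](C)(C)C)C=C(C)[C@H]12
F6 | step 9 | (4R,5S,10R,11R)-longipin-2-ene-1,7,9-trione | O=C1CC(=O)[C@@]2(C)[C@@H]3C(=O)C=C(C)[C@H]2[C@@H]3C1(C)C
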